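**Plan**
- Retr: cut (i) the CH2–CH2 bond between the second and third chain carbons (from the ring) of the decyl group, giving an octyl half and a 2-(pyridin-3-yl)ethyl half; (ii) the ring C5–chain bond of that half, as a propanoate side chain; (iii) the C(=O)–nonyl bond of the ketone.
- Forward: the pyridine ring is bought intact. Ketone by Weinreb acylation, propanoate arm by Negishi coupling, saponification, then mixed Kolbe electrolysis with nonanoic acid joins the chain.
- Enabling feature: the two chain carbons being joined are plain CH2 groups, the ring-side one homobenzylic to pyridine C5, so both halves can be primary, unstabilised radicals formed from carboxylates by loss of CO2. The pyridine ring with its C3 aryl ketone is electron-poor and inert at the anode.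
- Helpers: the two CO2H groups are traceless activators, lost in the key step itself.
- Stereochemistry: the target is achiral (no stereocentre, no stereogenic double bond), so nothing has to be set.

Key step: step 4

Remark: compounds 1, 2 (1 M in Et2O), 5 (0.5 M in THF) and 9 are taken as catalogue items.

**Step 1**
Reactants: 1 5-bromo-N-methoxy-N-methylnicotinamide; 2 nonylmagnesium bromide
Product: 4 1-(5-bromopyridin-3-yl)decan-1-one, via bromomagnesium hemiaminal chelate 3 (not isolated)
Conditions: 2 (1.2 equiv), THF, −10 → 0 °C; then sat. aq NH4Cl
Reagents that add atoms: none
Why: Weinreb ketone synthesis; the five-membered N-methoxy magnesium chelate 3 survives until work-up and so prevents over-addition, and a primary alkyl Grignard should acylate at ≤ 0 °C faster than it exchanges with the 3-bromopyridine.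

**Step 2**
Reactants: 4 1-(5-bromopyridin-3-yl)decan-1-one; 5 (3-ethoxy-3-oxopropyl)zinc bromide
Product: 6 ethyl 3-(5-decanoylpyridin-3-yl)propanoate
Conditions: 5 (1.5 equiv), Pd(OAc)2 (2 mol %), SPhos (4 mol %), THF, 50 °C
Reagents that add atoms: none
Why: Negishi C(sp2)–C(sp3) coupling; the electron-poor bromopyridine should add oxidatively with ease, and the ester-chelated homoenolate zinc reagent neither adds to nor enolises the ketone.

**Step 3**
Reactants: 6 ethyl 3-(5-decanoylpyridin-3-yl)propanoate
Product: 8 3-(5-decanoylpyridin-3-yl)propanoic acid, via lithium carboxylate 7 (not isolated)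
Conditions: LiOH·H2O (2 equiv), THF/MeOH/H2O, 0 °C → rt; then 1 M HCl to pH ≈ 4.5, extraction
Reagents that add atoms: lithium hydroxide, [Li+].[OH-]
Why: ester saponification (BAc2) under conditions that leave the aryl alkyl ketone untouched; acidification to the isoelectric region should release the neutral, lipophilic keto acid for extraction.

**Step 4**
Reactants: 8 3-(5-decanoylpyridin-3-yl)propanoic acid; 9 nonanoic acid
Product: 10 1-(5-decylpyridin-3-yl)decan-1-one
Conditions: 9 (8 equiv), KOH (10 mol % of total acid), MeOH, undivided cell, Pt anode (ca. 0.2 A cm−2)/Pt cathode, constant current, 25–35 °C, ca. 1.3 F per mol of total acid; aq NaHCO3 wash, silica (hexane, then hexane/EtOAc)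
Reagents that add atoms: none
Why: At the platinum anode at high current density the carboxylates of 8 and 9 are each oxidised by one electron to acyloxy radicals that lose CO2 in the electrode layer, and the octyl radical and the 2-(5-decanoylpyridin-3-yl)ethyl radical so formed combine to give the C(sp3)–C(sp3) bond between the second and third carbon of the decyl chain (counted from the ring), while protons are discharged as H2 at the cathode. The closest known reaction type is the mixed (crossed) Kolbe electrolysis of two alkanoic acids with the cheaper acid in excess, which is known to tolerate ketones and pyridine. No ring is closed and no stereocentre is formed. The step needs cross- over homo-coupling, which the eightfold excess of 9 should secure statistically, the co-formed hexadecane being non-polar and removable on silica. It also needs radical coupling instead of further oxidation to a cation (Hofer–Moest path), which is secured because both radicals are primary and unstabilised, the pyridine ring standing one carbon further off than benzylic. Finally the electron-poor 3-acylpyridine ring and the ketone resist anodic oxidation, the pyridine stays unprotonated in the weakly acidic carboxylate buffer so that Minisci-type radical addition to the ring is slow, and proton discharge at platinum should outrun cathodic reduction of the aryl ketone.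

**Compound list**
1 | 5-bromo-N-methoxy-N-methylnicotinamide | CON(C)C(=O)c1cncc(Br)c1 | starting material
2 | nonylmagnesium bromide | CCCCCCCCC[Mg]Br | starting material
3 | bromomagnesium hemiaminal chelate of 1-(5-bromopyridin-3-yl)-1-[methoxy(methyl)amino]decan-1-ol | CCCCCCCCCC(O[Mg]Br)(N(C)OC)c1cncc(Br)c1 | intermediate
4 | 1-(5-bromopyridin-3-yl)decan-1-one | CCCCCCCCCC(=O)c1cncc(Br)c1 | intermediate
5 | (3-ethoxy-3-oxopropyl)zinc bromide | CCOC(=O)CC[Zn]Br | starting material
6 | ethyl 3-(5-decanoylpyridin-3-yl)propanoate | CCCCCCCCCC(=O)c1cncc(CCC(=O)OCC)c1 | intermediate
7 | lithium 3-(5-decanoylpyridin-3-yl)propanoate | [Li+].[O-]C(=O)CCc1cncc(C(=O)CCCCCCCCC)c1 | intermediate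
8 | 3-(5-decanoylpyridin-3-yl)propanoic acid | CCCCCCCCCC(=O)c1cncc(CCC(=O)O)c1 | intermediate
9 | nonanoic acid | CCCCCCCCC(=O)O | starting material
10 | 1-(5-decylpyridin-3-yl)decan-1-one | CCCCCCCCCCc1cncc(C(=O)CCCCCCCCC)c1 | target

Total step count: 4. Longest linear sequence: 4 steps (1 → 4 → 6 → 8 → 10).

**Steps most likely to fail**

Step 4. The valuable radical may be lost to homocoupling or disproportionation, the anode may passivate, the aryl ketone may be reduced at the cathode, or alkyl radicals may add to the pyridine ring. Fallback: setting out from bromide 4, the whole chain is attached at the ring carbon instead. Dec-1-ene is hydroborated with 9-BBN-H (THF, 0 °C → rt) to B-decyl-9-borabicyclo[3.3.1]nonane F1. This is coupled with 4 in a B-alkyl Suzuki–Miyaura reaction (Pd(dppf)Cl2, aq K3PO4, THF/DMF, 60 °C), which comes back to the route at target 10.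

Step 2. Transmetalation may be slow through catalyst binding by the pyridine nitrogen, and protodezincation of the reagent or hydrodebromination may compete. Fallback: setting out from 4, a Heck reaction with ethyl acrylate (Pd(OAc)2, P(o-tol)3, NaOAc, DMAc, 120 °C) should give ethyl (E)-3-(5-decanoylpyridin-3-yl)acrylate F2. Hydrogenation of its C=C bond (H2 1 atm, Pd/C, EtOAc, rt, stopped after one equivalent) comes back to the route at ester 6.

Step 1. Bromine–magnesium exchange at the ring or addition of the Grignard reagent to the pyridine ring may compete with the slower acylation of the amide. Fallback: setting out from 2, addition to commercial 5-bromonicotinaldehyde at −78 °C in THF, where carbonyl addition is much faster than exchange, should give racemic 1-(5-bromopyridin-3-yl)decan-1-ol F3. Its stereocentre is erased by Dess–Martin oxidation (CH2Cl2, NaHCO3, rt), which comes back to the route at ketone 4.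

**Further compounds**
F1 | step 4 | B-decyl-9-borabicyclo[3.3.1]nonane | CCCCCCCCCCB1C2CCCC1CCC2
F2 | step 2 | ethyl (E)-3-(5-decanoylpyridin-3-yl)acrylate | CCCCCCCCCC(=O)c1cncc(/C=C/C(=O)OCC)c1
F3 | step 1 | 1-(5-bromopyridin-3-yl)decan-1-ol (racemic) | CCCCCCCCCC(O)c1cncc(Br)c1
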